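## The problem

Robinetinidol-(4α,8)-gallocatechin (25) consists of two flavan-3-ol units held together by one C–C bond, from C4 of the upper pyran ring C to C8' of the phloroglucinol ring D of the lower unit. It has five stereocentres in two sets that cannot communicate: C2, C3 and C4 above (2R,3S,4S, all-trans) and C2' and C3' below (2R,3S, trans). Within a set one centre can steer its neighbour (the C3 oxygen directs the entry at C4, the C3' oxygen directs C2'), but each set needs its own absolute source. The interflavan bond must be made at C8' and not at C6', the other open position of ring D. The eleven hydroxyls include two pyrogallol rings (B and E) that do not survive base and air, and the benzylic C–O and C–C bonds of both pyran rings do not tolerate strong acid. All protection must therefore fall off at the end under neutral conditions. The feature that invites the key step is that C2' is benzylic to ring E and the ring E hydroxyl para to it lies between two oxygen substituents. A seco compound with a plain CH2 at C2' can therefore be oxidised to a para-quinone methide whose exocyclic carbon is C2', within reach of the ring D oxygen on C8a'. C2' thus needs no oxygen function until the last skeletal step, and the open chain has to carry only C3'.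

## Retrosynthesis

**25 from 24.** The last cut removes nine O-benzyl groups from 24 by hydrogenolysis. Benzyl is preferred to methyl or silyl ethers because its removal is neutral and touches neither the pyrogallol rings nor the interflavan bond. The forward step only has to spare the two cyclic benzylic ethers.

**24 from 22 (key disconnection).** The O1'–C2' bond of ring F is cut, leading back to triol 22, in which C2' is a methylene group and the ring D and ring E phenols are free. The neighbouring cuts are less attractive. Cutting O1'–C8a' would need a nucleophilic aromatic substitution on an electron-rich ring. A C2' cation from a 1,2-diol would mean carrying a second oxygen and a second stereocentre that is then destroyed. Precursor 22 has one ring and one stereocentre fewer than 24. The forward step must oxidise ring E only (via quinone methide 23), close the ring through the C8a' oxygen and place the ring E aryl group trans to the C3' benzyloxy group.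

**22 from 4 and 20.** The C4–C8' bond is cut, giving the flavan-3,4-diol diacetate 4 as electrophile and the seco-gallocatechin diphenol 20 as nucleophile, with acetate 21 as the coupling product. A Friedel–Crafts arylation of a flavan-4-yl cation is the established way to this bond and is convergent. It is placed before ring F is closed because the strategy needs the open chain at the oxidation stage. The C3 oxygen carries acetate, not benzyl, so that it can take part at C4 and enforce 3,4-trans entry. The acetate is removed (21 to 22) before the oxidation so that no base meets the finished ring F. The forward step must select C8' over C6' and the α face of C4.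

**4 from 1.** The upper unit goes back through diol 3 and ketone 2 to (+)-dihydrorobinetin 1, which supplies C2 and C3 in the correct absolute sense. Only functional-group changes are involved: benzylation of the four phenols, carbonyl reduction and acetylation. This is shorter than any de novo construction of ring C.

**20 from 16 and 14.** After removal of two MOM groups (19) and the C3' benzyl ether (18), the C4'–C4a' bond is cut to the ring D aryllithium 17, made from MOM ether 16, and the ring E benzyl oxirane 14. An aryl anion opening a terminal epoxide fixes the point of attachment on ring D by the directing group. An acid-mediated alkylation of a phloroglucinol ether by the epoxide would not, and would endanger the carbinol centre. The forward step must lithiate between the MOM ether and a benzyl ether and open the epoxide at its CH2 end.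

**14 from 10 and 11.** The bond from C2' to ring E is cut to the aryl Grignard reagent 12 (from bromide 10) and (R)-epichlorohydrin 11, via chlorohydrin 13. The C3' stereocentre is bought, not made, and no bond to it is broken on the way to 20.

**10 and 16 from 5 and 15.** Bromide 10 comes from 1,3-bis(benzyloxy)benzene 5 by hydroxylation between the two ethers (8), para bromination (9) and MOM protection. MOM ether 16 comes from 3,5-bis(benzyloxy)phenol 15. The MOM group on ring E marks the oxygen that must be free in the key step. The MOM group on ring D marks the oxygen that becomes O1'.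

## Roads not taken

**Alternative 1:** Ring D would be cut at C7'–C8' and C4a'–C8a'. In the forward sense a Danheiser benzannulation would join the 4α-silyloxyalkyne A2 of the benzylated upper unit with the 3-benzyloxy-2-cinnamylcyclobutenone A3 on heating, to give the resorcinol monosilyl ether A1. Its merit is real: every substituent of ring D is placed by construction, so there is no C6'/C8' question, and here it is better than the chosen plan, which relies on an intrinsic preference in step 13. Its weak points are the partners and the distance still to go. A2 is a silyl ynol ether on a doubly activated benzylic carbon and would be fragile. A3 needs its own multi-step synthesis. A1 still lacks ring F, whose closure would require benzylation, an asymmetric dihydroxylation of the alkene under pure reagent control, desilylation and a cation cyclisation. The chosen plan sets against the regiochemical advantage a much shorter end game, simple aromatic building blocks and a C3' centre taken from epichlorohydrin.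

**Alternative 2:** Ring C would be cut at C2=C3. Ring-closing metathesis of diene A5 (C4 vinyl group and ring A aryl enol ether) with a ruthenium alkylidene such as the second-generation Grubbs catalyst would give the 4-aryl-4H-flavene A4. Hydroboration and oxidation anti to the C4 aryl group would then set C2 and C3 from C4. It is better in one respect: the lower unit enters as a complete flavan-3-ol and ring F never has to be closed. The weak points are C4 and the metathesis. In A5 C4 is a stereocentre bearing two aryl groups and a vinyl group, with no neighbouring handle and too far from the lower unit to be controlled by it. The metathesis forms a trisubstituted enol ether conjugated to an electron-rich ring, which is slow. A4 is acid-labile and prone to double-bond migration. The chosen plan takes C2 and C3 from 1 and sets C4 by participation of the C3 acetate, both on firm ground.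

**Alternative 3:** Ring C would be cut at O1–C2 and C3–C4. Benzhydrol A7, in which C4 is already bonded to C8' of the complete lower unit, would lose water to a transient heterodiene across C4 and the ring A oxygen. This would add the (E)-styrenyl boronate A8 in a hetero-Diels–Alder reaction to give the C3 boronate A6, which oxidises with retention to the C3 alcohol. On paper this is the shortest road and it makes ring C and three stereocentres in one step; in step economy it is better than the chosen plan. Its weakness is stereocontrol. The two faces of the heterodiene differ only through the remote lower unit, so both diastereomeric upper units must be expected. The 2,4-cis arrangement needs one particular endo/exo mode. A vinyl boronate is also not an electron-rich dienophile. The chosen plan sets against the shorter count that every stereocentre is traced to a chiral-pool compound or to a neighbouring group one bond away.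

Key step: step 15

Remark on the chemistry: (+)-dihydrorobinetin 1 is assumed to be available as the natural (2R,3R) compound. Any C4 epimer of 3 formed in step 2 may be carried along, because C4 is ionised in step 13. Upper-unit locants (rings A, B, C) are unprimed; lower-unit locants (rings D, E, F) are primed.

## Route

Step 1
Reactants: 1 (+)-dihydrorobinetin
Product: 2 (2R,3R)-7-(benzyloxy)-3-hydroxy-2-[3,4,5-tris(benzyloxy)phenyl]chroman-4-one
Conditions: BnBr, K2CO3, DMF, rt, argon
Reagents that add atoms: benzyl bromide, BrCc1ccccc1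
Why: Williamson etherification of the four phenols; the C3 alcohol is not deprotonated by K2CO3, and mild base at room temperature under argon should avoid opening of the β-aryloxy ketone, so C2 and C3 stay as in 1.

Step 2
Reactants: 2 (2R,3R)-7-(benzyloxy)-3-hydroxy-2-[3,4,5-tris(benzyloxy)phenyl]chroman-4-one
Product: 3 (2R,3S,4R)-7-(benzyloxy)-2-[3,4,5-tris(benzyloxy)phenyl]chromane-3,4-diol
Conditions: NaBH4, THF/EtOH, 0 °C
Reagents that add atoms: none
Why: Borohydride reduction of the aryl ketone; axial hydride delivery should give mainly the equatorial C4 alcohol (3,4-trans), as is usual for 2,3-trans-dihydroflavonols, and the C4 configuration is in any case lost in step 13.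

Step 3
Reactants: 3 (2R,3S,4R)-7-(benzyloxy)-2-[3,4,5-tris(benzyloxy)phenyl]chromane-3,4-diol
Product: 4 (2R,3R,4R)-7-(benzyloxy)-2-[3,4,5-tris(benzyloxy)phenyl]chromane-3,4-diyl diacetate
Conditions: Ac2O, pyridine, DMAP (cat.), CH2Cl2, rt
Reagents that add atoms: acetic anhydride, CC(=O)OC(C)=O
Why: DMAP-catalysed acylation of both secondary alcohols; the benzylic 4-acetate becomes the leaving group and the 3-acetate the participating group of step 13.

Step 4
Reactants: 5 1,3-bis(benzyloxy)benzene
Product: 8 2,6-bis(benzyloxy)phenol, via 2,6-bis(benzyloxy)phenyllithium 6 (not isolated), via dimethyl 2,6-bis(benzyloxy)phenylboronate 7 (not isolated)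
Conditions: n-BuLi, THF, 0 °C → rt; B(OMe)3, −78 °C → rt; H2O2, NaOH, H2O, 0 °C
Reagents that add atoms: hydrogen peroxide, OO
Why: Directed ortho-metalation at the C–H flanked by both ether oxygens, borylation and oxidative C–B to C–O conversion, the standard passage from a 1,3-dialkoxybenzene to a 2,6-dialkoxyphenol.

Step 5
Reactants: 8 2,6-bis(benzyloxy)phenol
Product: 9 2,6-bis(benzyloxy)-4-bromophenol
Conditions: NBS, CH2Cl2, −40 → 0 °C
Reagents that add atoms: N-bromosuccinimide, BrN1C(=O)CCC1=O
Why: Electrophilic aromatic bromination; the free hydroxyl is the strongest activator and its only open ortho or para position is the para carbon, as in the bromination of 2,6-dimethoxyphenol.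

Step 6
Reactants: 9 2,6-bis(benzyloxy)-4-bromophenol
Product: 10 1,3-bis(benzyloxy)-5-bromo-2-(methoxymethoxy)benzene
Conditions: MOMCl, i-Pr2NEt, CH2Cl2, 0 → 40 °C
Reagents that add atoms: chloromethyl methyl ether, COCCl
Why: O-alkylation to the MOM acetal, which tolerates the organomagnesium, organolithium and NaH steps and is later lost in dilute acid without touching benzyl ethers.

Step 7
Reactants: 10 1,3-bis(benzyloxy)-5-bromo-2-(methoxymethoxy)benzene; 11 (R)-epichlorohydrin
Product: 13 (2R)-1-[3,5-bis(benzyloxy)-4-(methoxymethoxy)phenyl]-3-chloropropan-2-ol, via arylmagnesium bromide 12 (not isolated)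
Conditions: Mg, THF, 50 °C; then CuI (10 mol %), 11, −40 → 0 °C
Reagents that add atoms: none
Why: Grignard formation followed by CuI-catalysed (monovalent copper) opening of the epoxide at its CH2 end, which is faster than displacement of chloride; no bond to the carbinol carbon is broken, so the configuration of 11 is kept.

Step 8
Reactants: 13 (2R)-1-[3,5-bis(benzyloxy)-4-(methoxymethoxy)phenyl]-3-chloropropan-2-ol
Product: 14 (2R)-2-[3,5-bis(benzyloxy)-4-(methoxymethoxy)benzyl]oxirane
Conditions: K2CO3, MeOH, rt
Reagents that add atoms: none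
Why: Intramolecular Williamson reaction of the alkoxide on the primary chloride; the C–O bond at the stereocentre is untouched, so the (R) centre that becomes C3' persists.

Step 9
Reactants: 15 3,5-bis(benzyloxy)phenol
Product: 16 1,3-bis(benzyloxy)-5-(methoxymethoxy)benzene
Conditions: MOMCl, i-Pr2NEt, CH2Cl2, 0 °C → rt
Reagents that add atoms: chloromethyl methyl ether, COCCl
Why: MOM ether formation; the acetal protects the future O1' and is the directing group for step 10.

Step 10
Reactants: 16 1,3-bis(benzyloxy)-5-(methoxymethoxy)benzene; 14 (2R)-2-[3,5-bis(benzyloxy)-4-(methoxymethoxy)benzyl]oxirane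
Product: 18 (2R)-1-[2,4-bis(benzyloxy)-6-(methoxymethoxy)phenyl]-3-[3,5-bis(benzyloxy)-4-(methoxymethoxy)phenyl]propan-2-ol, via aryllithium 17 (not isolated)
Conditions: n-BuLi, THF, 0 °C; then −78 °C, 14, BF3·OEt2
Reagents that add atoms: none
Why: Directed ortho-metalation, in which the chelating MOM ether should steer n-BuLi to the C–H between the MOM ether and a benzyl ether (the future C4a'), then BF3-assisted opening of the terminal epoxide at CH2; the C4'–C4a' bond forms without touching the carbinol centre.

Step 11
Reactants: 18 (2R)-1-[2,4-bis(benzyloxy)-6-(methoxymethoxy)phenyl]-3-[3,5-bis(benzyloxy)-4-(methoxymethoxy)phenyl]propan-2-ol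
Product: 19 (2R)-2-(benzyloxy)-1-[2,4-bis(benzyloxy)-6-(methoxymethoxy)phenyl]-3-[3,5-bis(benzyloxy)-4-(methoxymethoxy)phenyl]propane
Conditions: NaH, BnBr, n-Bu4NI (cat.), THF/DMF, 0 °C → rt
Reagents that add atoms: benzyl bromide, BrCc1ccccc1
Why: Williamson benzylation of the secondary alkoxide; the benzyl ether on the future C3' is the group that later directs the ring closure.

Step 12
Reactants: 19 (2R)-2-(benzyloxy)-1-[2,4-bis(benzyloxy)-6-(methoxymethoxy)phenyl]-3-[3,5-bis(benzyloxy)-4-(methoxymethoxy)phenyl]propane
Product: 20 3,5-bis(benzyloxy)-2-[(2R)-2-(benzyloxy)-3-(3,5-bis(benzyloxy)-4-hydroxyphenyl)propyl]phenol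
Conditions: HCl (cat.), MeOH/THF, 45 °C
Reagents that add atoms: none
Why: Acid-catalysed acetal exchange with methanol removes both aryl MOM groups while benzyl ethers are stable; the large excess of methanol traps the formaldehyde unit and keeps it off the nucleophilic ring D.

Step 13
Reactants: 4 (2R,3R,4R)-7-(benzyloxy)-2-[3,4,5-tris(benzyloxy)phenyl]chromane-3,4-diyl diacetate; 20 3,5-bis(benzyloxy)-2-[(2R)-2-(benzyloxy)-3-(3,5-bis(benzyloxy)-4-hydroxyphenyl)propyl]phenol
Product: 21 (2R,3S,4S)-7-(benzyloxy)-4-{4,6-bis(benzyloxy)-3-[(2R)-2-(benzyloxy)-3-(3,5-bis(benzyloxy)-4-hydroxyphenyl)propyl]-2-hydroxyphenyl}-2-[3,4,5-tris(benzyloxy)phenyl]chroman-3-yl acetate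
Conditions: BF3·OEt2 (0.3 equiv), CH2Cl2, −40 → 0 °C, 20 in excess
Reagents that add atoms: none
Why: Friedel–Crafts arylation of a flavan-4-yl cation: BF3 ionises the benzylic 4-acetate, the 3-acetate bridges the β face as in a 1,2-trans glycosylation, and the arene therefore enters from the α face to give the 3,4-trans (4S) product. Ring D is the only phloroglucinol-type ring present and should react at C8' (ortho to the free hydroxyl, one flanking benzyloxy group) in preference to C6' (two flanking benzyloxy groups), as C8 does in benzylated flavan-3-ols.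

Step 14
Reactants: 21 (2R,3S,4S)-7-(benzyloxy)-4-{4,6-bis(benzyloxy)-3-[(2R)-2-(benzyloxy)-3-(3,5-bis(benzyloxy)-4-hydroxyphenyl)propyl]-2-hydroxyphenyl}-2-[3,4,5-tris(benzyloxy)phenyl]chroman-3-yl acetate
Product: 22 (2R,3S,4S)-7-(benzyloxy)-4-{4,6-bis(benzyloxy)-3-[(2R)-2-(benzyloxy)-3-(3,5-bis(benzyloxy)-4-hydroxyphenyl)propyl]-2-hydroxyphenyl}-2-[3,4,5-tris(benzyloxy)phenyl]chroman-3-ol
Conditions: K2CO3, MeOH/THF, rt, argon
Reagents that add atoms: none
Why: Base-catalysed transesterification removes the acetate; it is done before ring F exists, so that no base meets a 2-arylchroman with a free para hydroxyl, which could reopen.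

Step 15
Reactants: 22 (2R,3S,4S)-7-(benzyloxy)-4-{4,6-bis(benzyloxy)-3-[(2R)-2-(benzyloxy)-3-(3,5-bis(benzyloxy)-4-hydroxyphenyl)propyl]-2-hydroxyphenyl}-2-[3,4,5-tris(benzyloxy)phenyl]chroman-3-ol
Product: 24 nona-O-benzyl robinetinidol-(4α→8)-gallocatechin with free C3 hydroxyl and free ring E para hydroxyl, via ring E para-quinone methide 23 (not isolated)
Conditions: Ag2O (about 1 equiv), CH2Cl2, rt, dark, argon
Reagents that add atoms: none
Why: Ag2O (monovalent silver) removes two electrons and two protons from the ring E phenol, whose phenoxyl radical is stabilised by the two ortho benzyloxy groups, and gives para-quinone methide 23 with C2' as exocyclic carbon. The ring D hydroxyl on C8a' then adds to C2' in an oxa-conjugate (1,6-) addition that restores the aromaticity of ring E and forms the O1'–C2' bond. The closest known reaction type is the Ag2O oxidation of 4-alkyl-2,6-dialkoxyphenols to para-quinone methides with intramolecular capture by an oxygen nucleophile. Ring F closes in the 6-exo-trig mode, the C2'=C(ring E) double bond lying outside the new ring. The new stereocentre C2' is controlled by C3': in the chair-like transition state the C3' benzyloxy group and the quinoid ring on C2' are both pseudo-equatorial, which leads to the 2',3'-trans (2'R) chroman; as long as the para hydroxyl is free the addition is reversible, and this diequatorial isomer is also the more stable one. The step needs ring E to be oxidised in preference to ring D; the ring D phenol has its benzyloxy groups meta to the hydroxyl and no para alkyl group, so it gains no comparable stabilisation and should stay intact. It also needs the C8a' oxygen to win over the C3 hydroxyl, which ring size secures (six against nine members). About one equivalent of oxidant is used because 24 is still a syringyl-type phenol and must not be oxidised again.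

Step 16
Reactants: 24 nona-O-benzyl robinetinidol-(4α→8)-gallocatechin with free C3 hydroxyl and free ring E para hydroxyl
Product: 25 robinetinidol-(4α,8)-gallocatechin
Conditions: H2 (1 atm), Pd(OH)2/C, THF/MeOH, rt
Reagents that add atoms: none
Why: Catalytic hydrogenolysis of nine O-benzyl ethers under neutral conditions; the cyclic benzylic C–O bonds of the two chroman rings and the interflavan bond should be cleaved far more slowly, and no stereocentre is involved.

## Compound list

1 | (+)-dihydrorobinetin, (2R,3R)-3,7-dihydroxy-2-(3,4,5-trihydroxyphenyl)chroman-4-one | Oc1ccc2c(c1)O[C@H](c1cc(O)c(O)c(O)c1)[C@@H](O)C2=O | starting material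
2 | (2R,3R)-7-(benzyloxy)-3-hydroxy-2-[3,4,5-tris(benzyloxy)phenyl]chroman-4-one | c1ccccc1COc1ccc2c(c1)O[C@H](c1cc(OCc3ccccc3)c(OCc3ccccc3)c(OCc3ccccc3)c1)[C@@H](O)C2=O | intermediate
3 | (2R,3S,4R)-7-(benzyloxy)-2-[3,4,5-tris(benzyloxy)phenyl]chromane-3,4-diol | c1ccccc1COc1ccc2c(c1)O[C@H](c1cc(OCc3ccccc3)c(OCc3ccccc3)c(OCc3ccccc3)c1)[C@@H](O)[C@@H]2O | intermediate
4 | (2R,3R,4R)-7-(benzyloxy)-2-[3,4,5-tris(benzyloxy)phenyl]chromane-3,4-diyl diacetate | c1ccccc1COc1ccc2c(c1)O[C@H](c1cc(OCc3ccccc3)c(OCc3ccccc3)c(OCc3ccccc3)c1)[C@@H](OC(C)=O)[C@@H]2OC(C)=O | intermediate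
5 | 1,3-bis(benzyloxy)benzene | c1ccc(COc2cccc(OCc3ccccc3)c2)cc1 | starting material
6 | 2,6-bis(benzyloxy)phenyllithium | [Li]c1c(OCc2ccccc2)cccc1OCc1ccccc1 | intermediate (not isolated)
7 | dimethyl 2,6-bis(benzyloxy)phenylboronate | COB(OC)c1c(OCc2ccccc2)cccc1OCc1ccccc1 | intermediate (not isolated)
8 | 2,6-bis(benzyloxy)phenol | Oc1c(OCc2ccccc2)cccc1OCc1ccccc1 | intermediate
9 | 2,6-bis(benzyloxy)-4-bromophenol | Oc1c(OCc2ccccc2)cc(Br)cc1OCc1ccccc1 | intermediate
10 | 1,3-bis(benzyloxy)-5-bromo-2-(methoxymethoxy)benzene | COCOc1c(OCc2ccccc2)cc(Br)cc1OCc1ccccc1 | intermediate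
11 | (R)-epichlorohydrin | ClC[C@H]1CO1 | starting material
12 | [3,5-bis(benzyloxy)-4-(methoxymethoxy)phenyl]magnesium bromide | Br[Mg]c1cc(OCc2ccccc2)c(OCOC)c(OCc2ccccc2)c1 | intermediate (not isolated)
13 | (2R)-1-[3,5-bis(benzyloxy)-4-(methoxymethoxy)phenyl]-3-chloropropan-2-ol | ClC[C@H](O)Cc1cc(OCc2ccccc2)c(OCOC)c(OCc2ccccc2)c1 | intermediate
14 | (2R)-2-[3,5-bis(benzyloxy)-4-(methoxymethoxy)benzyl]oxirane | COCOc1c(OCc2ccccc2)cc(C[C@@H]2CO2)cc1OCc1ccccc1 | intermediate
15 | 3,5-bis(benzyloxy)phenol | Oc1cc(OCc2ccccc2)cc(OCc2ccccc2)c1 | starting material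
16 | 1,3-bis(benzyloxy)-5-(methoxymethoxy)benzene | COCOc1cc(OCc2ccccc2)cc(OCc2ccccc2)c1 | intermediate
17 | 2,4-bis(benzyloxy)-6-(methoxymethoxy)phenyllithium | COCOc1cc(OCc2ccccc2)cc(OCc2ccccc2)c1[Li] | intermediate (not isolated)
18 | (2R)-1-[2,4-bis(benzyloxy)-6-(methoxymethoxy)phenyl]-3-[3,5-bis(benzyloxy)-4-(methoxymethoxy)phenyl]propan-2-ol | COCOc1cc(OCc2ccccc2)cc(OCc2ccccc2)c1C[C@H](O)Cc1cc(OCc2ccccc2)c(OCOC)c(OCc2ccccc2)c1 | intermediate
19 | (2R)-2-(benzyloxy)-1-[2,4-bis(benzyloxy)-6-(methoxymethoxy)phenyl]-3-[3,5-bis(benzyloxy)-4-(methoxymethoxy)phenyl]propane | COCOc1cc(OCc2ccccc2)cc(OCc2ccccc2)c1C[C@H](OCc1ccccc1)Cc1cc(OCc2ccccc2)c(OCOC)c(OCc2ccccc2)c1 | intermediate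
20 | 3,5-bis(benzyloxy)-2-[(2R)-2-(benzyloxy)-3-(3,5-bis(benzyloxy)-4-hydroxyphenyl)propyl]phenol | Oc1cc(OCc2ccccc2)cc(OCc2ccccc2)c1C[C@H](OCc1ccccc1)Cc1cc(OCc2ccccc2)c(O)c(OCc2ccccc2)c1 | intermediate
21 | (2R,3S,4S)-7-(benzyloxy)-4-{4,6-bis(benzyloxy)-3-[(2R)-2-(benzyloxy)-3-(3,5-bis(benzyloxy)-4-hydroxyphenyl)propyl]-2-hydroxyphenyl}-2-[3,4,5-tris(benzyloxy)phenyl]chroman-3-yl acetate | c1ccccc1COc1ccc2c(c1)O[C@H](c1cc(OCc3ccccc3)c(OCc3ccccc3)c(OCc3ccccc3)c1)[C@@H](OC(C)=O)[C@@H]2c1c(OCc3ccccc3)cc(OCc3ccccc3)c(C[C@H](OCc3ccccc3)Cc3cc(OCc4ccccc4)c(O)c(OCc4ccccc4)c3)c1O | intermediate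
22 | (2R,3S,4S)-7-(benzyloxy)-4-{4,6-bis(benzyloxy)-3-[(2R)-2-(benzyloxy)-3-(3,5-bis(benzyloxy)-4-hydroxyphenyl)propyl]-2-hydroxyphenyl}-2-[3,4,5-tris(benzyloxy)phenyl]chroman-3-ol (key-step precursor) | c1ccccc1COc1ccc2c(c1)O[C@H](c1cc(OCc3ccccc3)c(OCc3ccccc3)c(OCc3ccccc3)c1)[C@@H](O)[C@@H]2c1c(OCc3ccccc3)cc(OCc3ccccc3)c(C[C@H](OCc3ccccc3)Cc3cc(OCc4ccccc4)c(O)c(OCc4ccccc4)c3)c1O | intermediate
23 | para-quinone methide of 22: ring E as 2,6-bis(benzyloxy)cyclohexa-2,5-dien-1-one with C2' as 4-ylidene carbon | c1ccccc1COc1ccc2c(c1)O[C@H](c1cc(OCc3ccccc3)c(OCc3ccccc3)c(OCc3ccccc3)c1)[C@@H](O)[C@@H]2c1c(OCc3ccccc3)cc(OCc3ccccc3)c(C[C@H](OCc3ccccc3)C=C3C=C(OCc4ccccc4)C(=O)C(OCc4ccccc4)=C3)c1O | intermediate (not isolated)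
24 | nona-O-benzyl robinetinidol-(4α→8)-gallocatechin: benzyl on O7, the three ring B oxygens, O5', O7', O3' and the two outer ring E oxygens; free C3 hydroxyl and free ring E para hydroxyl; (2R,3S,4S,2'R,3'S) | c1ccccc1COc1ccc2c(c1)O[C@H](c1cc(OCc3ccccc3)c(OCc3ccccc3)c(OCc3ccccc3)c1)[C@@H](O)[C@@H]2c1c(OCc3ccccc3)cc(OCc3ccccc3)c2c1O[C@H](c1cc(OCc3ccccc3)c(O)c(OCc3ccccc3)c1)[C@@H](OCc1ccccc1)C2 | intermediate
25 | robinetinidol-(4α,8)-gallocatechin | Oc1ccc2c(c1)O[C@H](c1cc(O)c(O)c(O)c1)[C@@H](O)[C@@H]2c1c(O)cc(O)c2c1O[C@H](c1cc(O)c(O)c(O)c1)[C@@H](O)C2 | target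

## Step count and risks

Total: 16 steps. Longest linear sequence: 12 steps (5 → 8 → 9 → 10 → 13 → 14 → 18 → 19 → 20 → 21 → 22 → 24 → 25).

**Step 15 (key step).** The ring closure may be slow because the C8a' hydroxyl is buttressed by the flavanyl group on C8'. The quinone methide could then tautomerise to the styrene-type enol ether (loss of the C3' centre), be attacked intermolecularly, or form with poor facial selectivity at C2'. Product 24 could also be oxidised again. The fallback gives up the late ring closure and sets out from diacetate 4 and commercial (+)-gallocatechin F1. The five phenols of F1 are benzylated (BnBr, K2CO3, DMF) to 5,7,3',4',5'-penta-O-benzylgallocatechin F2. F2 is coupled with 4 at C8 under BF3·OEt2 catalysis to the dimer acetate F3. Transesterification (K2CO3, MeOH) gives the diol F4, and hydrogenolysis over Pd(OH)2/C returns to the route at 25.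

**Step 13.** Attack at C6' or at a phenol oxygen in place of C8', or leakage through the open cation to the 3,4-cis isomer, would give inseparable isomers. The fallback closes ring F before the interflavan bond is made, so that the nucleophile is an ordinary benzylated flavan-3-ol with its well-established C8 preference. It sets out from 20 and 4. Ag2O oxidation of 20 gives 3,5,7,3',5'-penta-O-benzylgallocatechin with free para hydroxyl on ring E, F5. BF3·OEt2-catalysed coupling of F5 with 4 gives the closed dimer acetate F6. Reductive removal of the acetate with i-Bu2AlH at −78 °C returns to the route at 24.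

**Step 10.** Metalation may occur at the C–H between the two benzyloxy groups or at a benzylic CH2 (followed by Wittig rearrangement), and excess base would open the epoxide. The fallback fixes the site by halogen and makes the anion by exchange at low temperature. It sets out from 15. Amine-mediated ortho bromination (NBS, cat. i-Pr2NH, CH2Cl2) gives 3,5-bis(benzyloxy)-2-bromophenol F7, and MOM protection gives its MOM ether F8. Bromine–lithium exchange (n-BuLi, THF, −78 °C) returns to the route at 17, which is carried on to 18 as in step 10.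

**Step 1.** Base may open the β-aryloxy ketone (epimerisation at C2 and C3) or promote dehydrogenation to the flavonol before the phenols are capped. The fallback removes the ketone first. It sets out from 1, which is reduced with NaBH4 to the free (2R,3S,4R)-flavan-3,4-diol, leucorobinetinidin F9. The four phenols of F9 are then benzylated (BnBr, K2CO3, DMF), returning to the route at 3.

## Further compounds

F1 | step 15 | (+)-gallocatechin, (2R,3S) | Oc1cc(O)c2c(c1)O[C@H](c1cc(O)c(O)c(O)c1)[C@@H](O)C2
F2 | step 15 | 5,7,3',4',5'-penta-O-benzyl-(+)-gallocatechin | c1ccccc1COc1cc(OCc3ccccc3)c2c(c1)O[C@H](c1cc(OCc3ccccc3)c(OCc3ccccc3)c(OCc3ccccc3)c1)[C@@H](O)C2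
F3 | step 15 | 3-O-acetyl-7,3',4',5'-tetra-O-benzylrobinetinidol-(4α→8)-5,7,3',4',5'-penta-O-benzylgallocatechin | c1ccccc1COc1ccc2c(c1)O[C@H](c1cc(OCc3ccccc3)c(OCc3ccccc3)c(OCc3ccccc3)c1)[C@@H](OC(C)=O)[C@@H]2c1c(OCc3ccccc3)cc(OCc3ccccc3)c2c1O[C@H](c1cc(OCc3ccccc3)c(OCc3ccccc3)c(OCc3ccccc3)c1)[C@@H](O)C2
F4 | step 15 | 7,3',4',5'-tetra-O-benzylrobinetinidol-(4α→8)-5,7,3',4',5'-penta-O-benzylgallocatechin (free C3 and C3' hydroxyls) | c1ccccc1COc1ccc2c(c1)O[C@H](c1cc(OCc3ccccc3)c(OCc3ccccc3)c(OCc3ccccc3)c1)[C@@H](O)[C@@H]2c1c(OCc3ccccc3)cc(OCc3ccccc3)c2c1O[C@H](c1cc(OCc3ccccc3)c(OCc3ccccc3)c(OCc3ccccc3)c1)[C@@H](O)C2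
F5 | step 13 | 3,5,7,3',5'-penta-O-benzyl-(+)-gallocatechin with free ring E para hydroxyl | c1ccccc1COc1cc(OCc3ccccc3)c2c(c1)O[C@H](c1cc(OCc3ccccc3)c(O)c(OCc3ccccc3)c1)[C@@H](OCc1ccccc1)C2
F6 | step 13 | 3-O-acetyl derivative of 24 | c1ccccc1COc1ccc2c(c1)O[C@H](c1cc(OCc3ccccc3)c(OCc3ccccc3)c(OCc3ccccc3)c1)[C@@H](OC(C)=O)[C@@H]2c1c(OCc3ccccc3)cc(OCc3ccccc3)c2c1O[C@H](c1cc(OCc3ccccc3)c(O)c(OCc3ccccc3)c1)[C@@H](OCc1ccccc1)C2
F7 | step 10 | 3,5-bis(benzyloxy)-2-bromophenol | Oc1cc(OCc2ccccc2)cc(OCc2ccccc2)c1Br
F8 | step 10 | 1,5-bis(benzyloxy)-2-bromo-3-(methoxymethoxy)benzene | COCOc1cc(OCc2ccccc2)cc(OCc2ccccc2)c1Br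
F9 | step 1 | leucorobinetinidin, (2R,3S,4R)-2-(3,4,5-trihydroxyphenyl)chromane-3,4,7-triol | Oc1ccc2c(c1)O[C@H](c1cc(O)c(O)c(O)c1)[C@@H](O)[C@@H]2O
A1 | alternative 1 | penta-O-benzylrobinetinidol carrying at C4 (4α) a 4-(benzyloxy)-6-hydroxy-2-(triisopropylsilyloxy)-3-[(E)-3-(3,4,5-tris(benzyloxy)phenyl)prop-2-enyl]phenyl group | c1ccccc1COc1ccc2c(c1)O[C@H](c1cc(OCc3ccccc3)c(OCc3ccccc3)c(OCc3ccccc3)c1)[C@@H](OCc1ccccc1)[C@@H]2c1c(O)cc(OCc3ccccc3)c(C/C=C/c3cc(OCc4ccccc4)c(OCc4ccccc4)c(OCc4ccccc4)c3)c1O[Si](C(C)C)(C(C)C)C(C)C
A2 | alternative 1 | penta-O-benzylrobinetinidol carrying at C4 (4α) a (triisopropylsilyloxy)ethynyl group | c1ccccc1COc1ccc2c(c1)O[C@H](c1cc(OCc3ccccc3)c(OCc3ccccc3)c(OCc3ccccc3)c1)[C@@H](OCc1ccccc1)[C@@H]2C#CO[Si](C(C)C)(C(C)C)C(C)C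
A3 | alternative 1 | 3-(benzyloxy)-2-[(E)-3-(3,4,5-tris(benzyloxy)phenyl)prop-2-enyl]cyclobut-2-en-1-one | O=C1CC(OCc2ccccc2)=C1C/C=C/c1cc(OCc2ccccc2)c(OCc2ccccc2)c(OCc2ccccc2)c1
A4 | alternative 2 | 7-(benzyloxy)-2-[3,4,5-tris(benzyloxy)phenyl]-4H-chromene bonded at C4 to C8 of hexa-O-benzylgallocatechin | c1ccccc1COc1ccc2c(c1)OC(c1cc(OCc3ccccc3)c(OCc3ccccc3)c(OCc3ccccc3)c1)=C[C@@H]2c1c(OCc3ccccc3)cc(OCc3ccccc3)c2c1O[C@H](c1cc(OCc3ccccc3)c(OCc3ccccc3)c(OCc3ccccc3)c1)[C@@H](OCc1ccccc1)C2
A5 | alternative 2 | hexa-O-benzylgallocatechin bearing at C8 a 1-arylprop-2-enyl group, aryl = 4-(benzyloxy)-2-{1-[3,4,5-tris(benzyloxy)phenyl]ethenyloxy}phenyl | C=C[C@@H](c1ccc(OCc2ccccc2)cc1OC(=C)c1cc(OCc2ccccc2)c(OCc2ccccc2)c(OCc2ccccc2)c1)c1c(OCc2ccccc2)cc(OCc2ccccc2)c2c1O[C@H](c1cc(OCc3ccccc3)c(OCc3ccccc3)c(OCc3ccccc3)c1)[C@@H](OCc1ccccc1)C2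
A6 | alternative 3 | deca-O-benzyl dimer skeleton with a pinacol boronate in place of the C3 oxygen | c1ccccc1COc1ccc2c(c1)O[C@H](c1cc(OCc3ccccc3)c(OCc3ccccc3)c(OCc3ccccc3)c1)[C@@H](B1OC(C)(C)C(C)(C)O1)[C@@H]2c1c(OCc3ccccc3)cc(OCc3ccccc3)c2c1O[C@H](c1cc(OCc3ccccc3)c(OCc3ccccc3)c(OCc3ccccc3)c1)[C@@H](OCc1ccccc1)C2
A7 | alternative 3 | [4-(benzyloxy)-2-hydroxyphenyl](hexa-O-benzylgallocatechin-8-yl)methanol, carbinol centre undefined | Oc1cc(OCc2ccccc2)ccc1C(O)c1c(OCc2ccccc2)cc(OCc2ccccc2)c2c1O[C@H](c1cc(OCc3ccccc3)c(OCc3ccccc3)c(OCc3ccccc3)c1)[C@@H](OCc1ccccc1)C2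
A8 | alternative 3 | (E)-4,4,5,5-tetramethyl-2-[2-(3,4,5-tris(benzyloxy)phenyl)ethenyl]-1,3,2-dioxaborolane | CC1(C)OB(/C=C/c2cc(OCc3ccccc3)c(OCc3ccccc3)c(OCc3ccccc3)c2)OC1(C)C
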